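**Plan**

Retrosynthesis: the four benzyl–O bonds and the enol Si–O bond are cut last. Ring C is then opened at C3–C4: C4 is a ketone carbon that can be carried as a silyl enol ether alkene, and its neighbour C3 lies next to C2, the benzylic carbon on O1, so C2 can be an aryl 1-phenylallyl ether whose vinyl group supplies C3.
Further cuts: O1–C2 (allylic etherification of an ortho-hydroxyacetophenone), the aryl–acetyl bond (ortho-bromination and lithiation of a symmetric phenol) and the aryl–CH2 bond of the diarylmethane (aryllithium plus aldehyde, then deoxygenation).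
Forward: ring A and the catechol ring are bought and joined through the CH2 bridge; the symmetric phenol is acetylated at either of its two equivalent ortho carbons, which fixes the benzyl group at C6; O1–C2 is made, the ketone is silylated, and ring C is closed last by metathesis.
Stereochemistry: the only stereocentre, C2 (R, as read from the target SMILES), is set by the chiral phosphoramidite in the iridium-catalysed etherification and is carried unchanged through metathesis, desilylation and hydrogenolysis.

Key step: step 11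

Assumption: with O-nucleophiles and cinnamyl carbonates the (Ra,Rc,Rc) phosphoramidite is taken to give the R ether; if the sense is the opposite, its mirror image is used.

**Route**

Step 1
Reactants: 1 2,4,6-trihydroxybenzaldehyde
Product: 2 2,6-dihydroxy-4-(4-methoxybenzyloxy)benzaldehyde
Conditions: 4-methoxybenzyl chloride (1.05 equiv), NaHCO3, KI (cat.), MeCN, 60 °C
Reagents that add atoms: 4-methoxybenzyl chloride, COc1ccc(CCl)cc1
Why: Williamson etherification with a weak base should stop at the 4-OH, which is the most acidic hydroxyl (para to the formyl group) and the only one not hydrogen-bonded to or flanked by the aldehyde.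

Step 2
Reactants: 2 2,6-dihydroxy-4-(4-methoxybenzyloxy)benzaldehyde
Product: 3 2,6-bis(benzyloxy)-4-(4-methoxybenzyloxy)benzaldehyde
Conditions: BnBr (2.5 equiv), K2CO3, DMF, 60 °C
Reagents that add atoms: benzyl bromide, BrCc1ccccc1
Why: Williamson etherification under forcing carbonate conditions alkylates the two chelated ortho hydroxyls, while the 4-methoxybenzyl ether and the aldehyde are inert to base.

Step 3
Reactants: 4 3-bromocatechol
Product: 5 1,2-bis(benzyloxy)-3-bromobenzene
Conditions: BnBr (2.3 equiv), K2CO3, DMF, 50 °C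
Reagents that add atoms: benzyl bromide, BrCc1ccccc1
Why: Double Williamson etherification of a catechol is routine and the aryl bromide is untouched.

Step 4
Reactants: 5 1,2-bis(benzyloxy)-3-bromobenzene; 3 2,6-bis(benzyloxy)-4-(4-methoxybenzyloxy)benzaldehyde
Product: 7 racemic [2,3-bis(benzyloxy)phenyl][2,6-bis(benzyloxy)-4-(4-methoxybenzyloxy)phenyl]methanol, via 2,3-bis(benzyloxy)phenyllithium 6 (not isolated)
Conditions: 5, n-BuLi (1.05 equiv), THF, −78 °C; then 3, −78 to 0 °C; then H2O
Reagents that add atoms: none
Why: Bromine–lithium exchange at −78 °C gives an ortho-alkoxy aryllithium that is stable at that temperature and adds 1,2 to the non-enolisable aldehyde; the carbinol centre is formed racemic and is removed in step 5.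

Step 5
Reactants: 7 racemic [2,3-bis(benzyloxy)phenyl][2,6-bis(benzyloxy)-4-(4-methoxybenzyloxy)phenyl]methanol
Product: 8 3,5-bis(benzyloxy)-4-[2,3-bis(benzyloxy)benzyl]phenol
Conditions: Et3SiH (5 equiv), CF3CO2H (10 equiv), CH2Cl2, 0 °C
Reagents that add atoms: none
Why: Ionic hydrogenation: the acid ionises the carbinol to a diarylmethyl cation stabilised by the trioxygenated ring, the silane reduces it, and the same acid cleaves the 4-methoxybenzyl ether (its cation is trapped by the silane) while plain benzyl aryl ethers should survive dilute acid at 0 °C.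

Step 6
Reactants: 8 3,5-bis(benzyloxy)-4-[2,3-bis(benzyloxy)benzyl]phenol
Product: 9 3,5-bis(benzyloxy)-4-[2,3-bis(benzyloxy)benzyl]-2-bromophenol
Conditions: NBS (1.0 equiv), CH2Cl2, −78 °C
Reagents that add atoms: N-bromosuccinimide, O=C1CCC(=O)N1Br
Why: Electrophilic aromatic bromination goes to the phenol ring (para blocked, both equivalent ortho carbons activated by three oxygens) far faster than to the catechol diether ring, and one equivalent at low temperature should stop at the monobromide.

Step 7
Reactants: 9 3,5-bis(benzyloxy)-4-[2,3-bis(benzyloxy)benzyl]-2-bromophenol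
Product: 11 1-{2,4-bis(benzyloxy)-3-[2,3-bis(benzyloxy)benzyl]-6-hydroxyphenyl}ethan-1-one, via ortho-lithiated lithium phenoxide 10 (not isolated)
Conditions: n-BuLi (2.2 equiv), THF, −78 °C; then MeC(O)N(OMe)Me (1.5 equiv), −78 to 0 °C; then H2O
Reagents that add atoms: N-methoxy-N-methylacetamide, CC(=O)N(C)OC
Why: Deprotonation of the phenol followed by bromine–lithium exchange gives a dianion that is acylated at carbon in a Weinreb ketone synthesis, the chelated tetrahedral adduct preventing over-addition; this avoids Lewis-acid acylation, which would endanger the benzyl ethers.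

Step 8
Reactants: 12 (E)-cinnamyl alcohol
Product: 13 (E)-cinnamyl methyl carbonate
Conditions: ClCO2Me, pyridine, CH2Cl2, 0 °C
Reagents that add atoms: methyl chloroformate, COC(=O)Cl
Why: Acylation of a primary allylic alcohol with a chloroformate is routine.

Step 9
Reactants: 11 1-{2,4-bis(benzyloxy)-3-[2,3-bis(benzyloxy)benzyl]-6-hydroxyphenyl}ethan-1-one; 13 (E)-cinnamyl methyl carbonate
Product: 15 1-{2,4-bis(benzyloxy)-3-[2,3-bis(benzyloxy)benzyl]-6-{[(1R)-1-phenylprop-2-en-1-yl]oxy}phenyl}ethan-1-one, via sodium phenoxide 14 (not isolated)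
Conditions: 11, NaH (1.0 equiv), THF, 0 °C; then 13 (1.3 equiv), [Ir(cod)Cl]2 (2 mol%), (Ra,Rc,Rc)-O,O'-(1,1'-binaphthalene-2,2'-diyl) N,N-bis(1-phenylethyl)phosphoramidite (4 mol%), THF, 50 °C
Reagents that add atoms: none
Why: Iridium-catalysed asymmetric allylic etherification: the iridium phosphoramidite complex ionises the carbonate to an allyliridium species that the phenoxide attacks at the phenyl-bearing terminus, giving the branched ether, and the ligand's configuration sets the R centre that becomes C2.

Step 10
Reactants: 15 1-{2,4-bis(benzyloxy)-3-[2,3-bis(benzyloxy)benzyl]-6-{[(1R)-1-phenylprop-2-en-1-yl]oxy}phenyl}ethan-1-one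
Product: 16 tert-butyl[(1-{2,4-bis(benzyloxy)-3-[2,3-bis(benzyloxy)benzyl]-6-{[(1R)-1-phenylprop-2-en-1-yl]oxy}phenyl}ethenyl)oxy]dimethylsilane
Conditions: TBSOTf (1.3 equiv), Et3N (3 equiv), CH2Cl2, 0 °C
Reagents that add atoms: tert-butyldimethylsilyl trifluoromethanesulfonate, CC(C)(C)[Si](C)(C)OS(=O)(=O)C(F)(F)F
Why: Soft enolisation of the methyl ketone (O-silylation, then loss of a methyl proton to the amine) gives the silyl enol ether; the excess amine keeps the medium non-acidic, so the ionisable allylic aryl ether and C2 should be untouched.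

Step 11
Reactants: 16 tert-butyl[(1-{2,4-bis(benzyloxy)-3-[2,3-bis(benzyloxy)benzyl]-6-{[(1R)-1-phenylprop-2-en-1-yl]oxy}phenyl}ethenyl)oxy]dimethylsilane
Product: 17 (2R)-5,7-bis(benzyloxy)-6-[2,3-bis(benzyloxy)benzyl]-4-(tert-butyldimethylsilyloxy)-2-phenyl-2H-chromene
Conditions: second-generation Hoveyda–Grubbs catalyst RuCl2(H2IMes)(=CH-C6H4-2-O-i-Pr) (10 mol%), 1,4-benzoquinone (20 mol%), degassed toluene (0.005 M), 60 °C, dark
Reagents that add atoms: none
Why: The ruthenium alkylidene first exchanges onto the monosubstituted vinyl group of the allylic ether, then adds intramolecularly across the 1,1-disubstituted silyl enol ether in a [2+2] cycloaddition, and the ruthenacyclobutane cycloreverts to give the C3=C4 double bond and, after turnover, ethylene. This is ring-closing olefin metathesis of a silyl enol ether; the closest known cases are enol ether–ene closures to cyclic silyl enol ethers (including 4-silyloxy-1,2-dihydroquinolines from N-allyl anilines) and diene closures to 2H-chromenes. Ring C closes as a six-membered ring with the new alkene endocyclic, C4 of the enol ether and the former vinyl carbon C3 being joined through the metallacycle. No stereocentre is created; C2 was fixed in step 9 and no bond to it is made or broken. The step needs chemoselectivity for ring closure over ruthenium hydride isomerisation of the allylic ether and over unproductive capture of the metal by the enol ether: the enol ether, flanked by two ortho substituents, cannot initiate, benzoquinone scavenges hydrides, high dilution disfavours cross-metathesis, and moderate temperature with exclusion of light should keep the 2H-chromene from electrocyclic ring opening that would racemise C2.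

Step 12
Reactants: 17 (2R)-5,7-bis(benzyloxy)-6-[2,3-bis(benzyloxy)benzyl]-4-(tert-butyldimethylsilyloxy)-2-phenyl-2H-chromene
Product: 18 (2R)-5,7-bis(benzyloxy)-6-[2,3-bis(benzyloxy)benzyl]-2-phenylchroman-4-one
Conditions: HF·pyridine, pyridine, THF, 0 °C
Reagents that add atoms: none
Why: Protodesilylation of the silyl enol ether (fluoride at silicon, proton at C3) reveals the C4 ketone in a buffered, mildly acidic medium in which no free enolate persists, so retro-oxa-Michael opening of ring C and loss of the C2 configuration should not occur.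

Step 13
Reactants: 18 (2R)-5,7-bis(benzyloxy)-6-[2,3-bis(benzyloxy)benzyl]-2-phenylchroman-4-one
Product: 19 (2R)-6-(2,3-dihydroxybenzyl)-5,7-dihydroxy-2-phenylchroman-4-one
Conditions: H2 (1 atm), 10% Pd/C, EtOAc–MeOH, rt
Reagents that add atoms: none
Why: Catalytic hydrogenolysis removes the four primary benzyl ethers much faster than it attacks the secondary benzylic C2–O1 bond or the aryl ketone, so stopping after uptake of four equivalents should give the free tetraphenol without touching C2.

**Compound list**

1 | 2,4,6-trihydroxybenzaldehyde | O=Cc1c(O)cc(O)cc1O | starting material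
2 | 2,6-dihydroxy-4-(4-methoxybenzyloxy)benzaldehyde | O=Cc1c(O)cc(OCc2ccc(OC)cc2)cc1O | intermediate
3 | 2,6-bis(benzyloxy)-4-(4-methoxybenzyloxy)benzaldehyde | O=Cc1c(OCc2ccccc2)cc(OCc2ccc(OC)cc2)cc1OCc1ccccc1 | intermediate
4 | 3-bromocatechol (3-bromobenzene-1,2-diol) | Oc1cccc(Br)c1O | starting material
5 | 1,2-bis(benzyloxy)-3-bromobenzene | Brc1cccc(OCc2ccccc2)c1OCc1ccccc1 | intermediate
6 | 2,3-bis(benzyloxy)phenyllithium | [Li]c1cccc(OCc2ccccc2)c1OCc1ccccc1 | intermediate
7 | racemic [2,3-bis(benzyloxy)phenyl][2,6-bis(benzyloxy)-4-(4-methoxybenzyloxy)phenyl]methanol | OC(c1cccc(OCc2ccccc2)c1OCc1ccccc1)c1c(OCc2ccccc2)cc(OCc2ccc(OC)cc2)cc1OCc1ccccc1 | intermediate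
8 | 3,5-bis(benzyloxy)-4-[2,3-bis(benzyloxy)benzyl]phenol | Oc1cc(OCc2ccccc2)c(Cc2cccc(OCc3ccccc3)c2OCc2ccccc2)c(OCc2ccccc2)c1 | intermediate
9 | 3,5-bis(benzyloxy)-4-[2,3-bis(benzyloxy)benzyl]-2-bromophenol | Oc1cc(OCc2ccccc2)c(Cc2cccc(OCc3ccccc3)c2OCc2ccccc2)c(OCc2ccccc2)c1Br | intermediate
10 | lithium 3,5-bis(benzyloxy)-4-[2,3-bis(benzyloxy)benzyl]-2-lithiophenoxide | [Li]Oc1cc(OCc2ccccc2)c(Cc2cccc(OCc3ccccc3)c2OCc2ccccc2)c(OCc2ccccc2)c1[Li] | intermediate
11 | 1-{2,4-bis(benzyloxy)-3-[2,3-bis(benzyloxy)benzyl]-6-hydroxyphenyl}ethan-1-one | CC(=O)c1c(O)cc(OCc2ccccc2)c(Cc2cccc(OCc3ccccc3)c2OCc2ccccc2)c1OCc1ccccc1 | intermediate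
12 | (E)-cinnamyl alcohol | OC/C=C/c1ccccc1 | starting material
13 | (E)-cinnamyl methyl carbonate | COC(=O)OC/C=C/c1ccccc1 | intermediate
14 | sodium 2-acetyl-3,5-bis(benzyloxy)-4-[2,3-bis(benzyloxy)benzyl]phenoxide | [Na+].CC(=O)c1c([O-])cc(OCc2ccccc2)c(Cc2cccc(OCc3ccccc3)c2OCc2ccccc2)c1OCc1ccccc1 | intermediate
15 | 1-{2,4-bis(benzyloxy)-3-[2,3-bis(benzyloxy)benzyl]-6-{[(1R)-1-phenylprop-2-en-1-yl]oxy}phenyl}ethan-1-one | C=C[C@H](c1ccccc1)Oc1cc(OCc2ccccc2)c(Cc2cccc(OCc3ccccc3)c2OCc2ccccc2)c(OCc2ccccc2)c1C(C)=O | intermediate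
16 | tert-butyl[(1-{2,4-bis(benzyloxy)-3-[2,3-bis(benzyloxy)benzyl]-6-{[(1R)-1-phenylprop-2-en-1-yl]oxy}phenyl}ethenyl)oxy]dimethylsilane | C=C[C@H](c1ccccc1)Oc1cc(OCc2ccccc2)c(Cc2cccc(OCc3ccccc3)c2OCc2ccccc2)c(OCc2ccccc2)c1C(=C)O[Si](C)(C)C(C)(C)C | intermediate
17 | (2R)-5,7-bis(benzyloxy)-6-[2,3-bis(benzyloxy)benzyl]-4-(tert-butyldimethylsilyloxy)-2-phenyl-2H-chromene | CC(C)(C)[Si](C)(C)OC1=C[C@H](c2ccccc2)Oc2cc(OCc3ccccc3)c(Cc3cccc(OCc4ccccc4)c3OCc3ccccc3)c(OCc3ccccc3)c21 | intermediate
18 | (2R)-5,7-bis(benzyloxy)-6-[2,3-bis(benzyloxy)benzyl]-2-phenylchroman-4-one | O=C1C[C@H](c2ccccc2)Oc2cc(OCc3ccccc3)c(Cc3cccc(OCc4ccccc4)c3OCc3ccccc3)c(OCc3ccccc3)c21 | intermediate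
19 | (2R)-6-(2,3-dihydroxybenzyl)-5,7-dihydroxy-2-phenylchroman-4-one | O=C1C[C@H](c2ccccc2)Oc2cc(O)c(Cc3cccc(O)c3O)c(O)c21 | target

**Step count and risks**

Total step count: 13. Longest linear sequence: 11 steps (1, 2, 4, 5, 6, 7, 9, 10, 11, 12, 13, from compound 1).

Step 11. The crowded enol ether, twisted out of the arene plane and carrying a bulky silyl group, may fail to enter the metallacycle. Hydride-mediated migration of the allylic double bond (which destroys C2) or catalyst decay would then outrun ring closure, and heating to force the reaction invites electrocyclic opening of the chromene. The fallback gives up metathesis and closes ring C at O1–C2 instead. It sets out from 11 and comes back at 18. Ketone 11 is condensed with N,N-dimethylformamide dimethyl acetal (toluene, 100 °C) to (E)-1-{2,4-bis(benzyloxy)-3-[2,3-bis(benzyloxy)benzyl]-6-hydroxyphenyl}-3-(dimethylamino)prop-2-en-1-one F1. Aqueous HCl in CH2Cl2 cyclises it to 5,7-bis(benzyloxy)-6-[2,3-bis(benzyloxy)benzyl]-4H-chromen-4-one F2. Asymmetric conjugate addition of phenylboronic acid then gives 18, using Pd(OCOCF3)2, the enantiomer of the tert-butyl pyridine-oxazoline ligand that places phenyl on the face leading to 2R, NH4PF6 and water in 1,2-dichloroethane at 60 °C. The route resumes at step 13.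

Step 9. The chelated, electron-poor ortho-acyl phenoxide may attack the allyliridium species slowly. The product ether, which carries a good phenoxide leaving group, may then be re-ionised by the catalyst, with drift to the linear ether and erosion of enantiopurity. The fallback makes the C2–O1 bond by a stereospecific substitution and needs no metal. It sets out from 11 and comes back at 15. Phenol 11 and commercial (S)-1-phenylprop-2-en-1-ol F3 are coupled in a Mitsunobu reaction (PPh3, diisopropyl azodicarboxylate, toluene, −20 °C). Inversion at the carbinol carbon should give the R ether 15; the low temperature and non-polar solvent are meant to suppress ion-pair scrambling and allylic transposition.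

Step 7. The dilithiated species may be quenched before acylation, by proton transfer from the acetyl group of the amide or by metalation of a neighbouring benzyl ether followed by rearrangement, returning phenol 8 or giving rearranged material. The fallback replaces the organolithium by cross-coupling. It sets out from 9 and comes back at 11. Stille coupling of 9 with tributyl(1-ethoxyvinyl)stannane (Pd(PPh3)4, toluene, 100 °C) gives 3,5-bis(benzyloxy)-4-[2,3-bis(benzyloxy)benzyl]-2-(1-ethoxyethenyl)phenol F4. Brief treatment with 1 M HCl in THF hydrolyses the enol ether to ketone 11.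

**Further compounds**

F1 | step 11 | (E)-1-{2,4-bis(benzyloxy)-3-[2,3-bis(benzyloxy)benzyl]-6-hydroxyphenyl}-3-(dimethylamino)prop-2-en-1-one | CN(C)/C=C/C(=O)c1c(O)cc(OCc2ccccc2)c(Cc2cccc(OCc3ccccc3)c2OCc2ccccc2)c1OCc1ccccc1
F2 | step 11 | 5,7-bis(benzyloxy)-6-[2,3-bis(benzyloxy)benzyl]-4H-chromen-4-one | O=c1ccoc2cc(OCc3ccccc3)c(Cc3cccc(OCc4ccccc4)c3OCc3ccccc3)c(OCc3ccccc3)c12
F3 | step 9 | (S)-1-phenylprop-2-en-1-ol | C=C[C@@H](c1ccccc1)O
F4 | step 7 | 3,5-bis(benzyloxy)-4-[2,3-bis(benzyloxy)benzyl]-2-(1-ethoxyethenyl)phenol | C=C(OCC)c1c(O)cc(OCc2ccccc2)c(Cc2cccc(OCc3ccccc3)c2OCc2ccccc2)c1OCc1ccccc1
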